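Assumption: the target is drawn without a descriptor for the C1–C1' axis and has no stereocentre, so the route is planned for the racemic biaryl and no step is asked to control the axis.

## Analysis of the target

The target (23) is an unsymmetrical 1,1'-binaphthalene. Half A (C1–C8a) carries OH on C2 and C5, OMe on C4 and CH3 on C7. Half B (C1'–C8a') carries CH3 on C2', OH on C4' and C6' and OMe on C5'. The only stereogenic element is the C1–C1' axis, flanked by C2–OH and H-8 on one side and C2'–CH3 and H-8' on the other; it should rotate slowly, but no configuration is asked for. The four free naphthols make the compound electron-rich and easily oxidised by air, so they are unmasked last, with protecting groups that come off without touching the two aryl methyl ethers. The difficulty is that the two halves differ in oxygenation pattern and are joined through two carbons that each have two ortho neighbours. A late biaryl cross-coupling would be slow, and an oxidative naphthol coupling would not be regioselective. The strategy rests on the ring C1'–C4' of half B. C4' (OH) and C3' (H) are what an aroylacetate leaves after annulation and decarboxylation, and C2' with its methyl and C1' with half A are the two carbons of a 1-arylpropyne. The C5' methoxy group occupies one of the two positions ortho to the acyl carbon, so a ring closure from C1' can only reach C8a'. Half A is a 1,3-dioxygenated ring fused to a meta-cresol ring, which suggests an alkoxy-aryne and an oxygenated diene.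

## Retrosynthetic reasoning

**23 back to 22.** The last operation removes the two benzyl ethers on O-5 and O-6'. Benzyl is chosen because hydrogenolysis is neutral and leaves the methyl ethers on C4 and C5' alone.

**22 back to 21 and 20.** The hydrogen on C3' stands where a carboxyl group was. C3' must be a 1,3-dicarbonyl carbon to be oxidisable in the key step, so the ester is a traceless activating group. Hydrolysis of 20 gives acid 21 and also frees O-2 of half A; 21 is a vinylogous β-keto acid and loses CO2 on heating to give 22.

**20 back to 5 and 19.** The bonds C2'–C3' and C1'–C8a' are cut. This removes the whole C1'–C4' ring and turns the hindered biaryl bond into an aryl–alkyne bond, whereas cutting the axis would leave two hindered naphthalenes to be joined. In the forward direction the α-radical of keto ester 5 has to add to the methyl-bearing alkyne carbon of 19, and the vinyl radical has to close on C8a'. In 19, O-2 of half A carries a pivalate rather than a benzyl ether, for three reasons: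
- the atom on O-2 lies 1,5 to the vinyl radical, and a benzylic CH2 there would invite hydrogen transfer;
- the acyl group makes half A harder to oxidise at the anode;
- it falls off in the hydrolysis that leads to 21, so no extra step is needed.

**19 back to 17 and 18, then 16 and 15.** The C1–C(sp) bond is cut (aryl iodide 17 plus propyne 18). Iodide 17 comes from iodonaphthol 16 by acylation, and 16 from naphthol 15 by iodination. The iodination is placed on the free 2-naphthol because that group directs an electrophile to C1.

**15 back to 13 and 12.** The bonds C1–C8a and C4–C4a are cut, which takes the oxygenated ring of half A apart into aryne 13 and diene 12. The diene delivers C1–C4 with the two oxygens already told apart: its acetal carbon becomes C4–OMe and its silyl enol ether carbon becomes C2–OH. The benzyloxy group of 13 steers the acetal carbon to the position next to it, so that C4–OMe ends peri to C5–O. Aryne 13 is released from iodo triflate 9, which goes back through 8 and 7 to orcinol (6). Diene 12 goes back through enone 11 to ketene acetal 10.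

**5 back to 4, 3, 2 and 1.** The C3'–C4' bond is cut (crossed ester condensation on benzoate 4). Ester 4 comes from 2,3-dihydroxybenzoic acid (1) by esterification to 2, benzylation of O-3 to 3 and methylation of O-2.

## Alternatives that were turned down

**Alternative 1:** The oxygenated ring of half A is built last: C1–C8a and C4–C4a are cut, with the finished half B already on the terminal carbon of the diene. In the forward direction a silylmethyl Grignard reagent would release the same aryne as 13 from its iodo triflate; the diene would add across it, and loss of one methoxy group would give A1, 5-(benzyloxy)-1-[4,6-bis(benzyloxy)-5-methoxy-2-methylnaphthalen-1-yl]-4-methoxy-7-methylnaphthalen-2-ol.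
- For: the regiochemistry of alkoxy-aryne additions is well understood. A1 needs only hydrogenolysis, with no ester to remove; on this end-game point it is stronger than the chosen route.
- Against: the diene carbon that must attack the aryne is the one bearing a di-ortho-substituted naphthyl group. Aryne additions to polarised dienes have stepwise character, and a hindered terminus favours four-membered closure at the acetal end or proton transfer over the six-membered closure. The diene also needs half B made first with a three-carbon ketone side chain on C1', and a defined enol ether geometry.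
- Comparison: the chosen route uses the same cycloaddition only where it is most dependable, on the unsubstituted diene 12. The bond to the axis carbon is made instead as an aryl–alkyne coupling, and half B grows directly on that alkyne.

**Alternative 2:** C1'–C2' is cut, so that the C1'–C4' ring closes by an aldol condensation. The precursor is a diaryl ketone (C1', between half A and the benzo ring of half B) with a four-carbon keto aldehyde chain ortho to it. A secondary amine with a weak acid would form the enamine of the aldehyde; its α-carbon C2' adds to the ketone C1', and dehydration with enolisation of the C4' ketone gives A2, 6-(benzyloxy)-1-[2,5-bis(benzyloxy)-4-methoxy-7-methylnaphthalen-1-yl]-4-hydroxy-5-methoxynaphthalene-2-carbaldehyde.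
- For: the conditions are mild and metal-free. A chiral amine could in principle set the axis, which the chosen route cannot do; that would matter only if one atropisomer were wanted.
- Against: the electrophile is a ketone between two electron-rich arenes with three ortho substituents around it, and is therefore a poor acceptor. Making that ketone next to a free γ-keto aldehyde is a problem in itself. C2' ends as CHO, so at least one extra reduction is needed to reach the methyl group.
- Comparison: the chosen route makes C1' a radical centre instead of attacking a hindered carbonyl, and takes the C2' methyl group directly from propyne.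

**Alternative 3:** C3' is inserted as one carbon into a 3-aryl-2-methylindanone, cutting C2'–C3' and C3'–C4'. A dihalocarbene from a haloform and an alkoxide base would cyclopropanate the silyl enol ether; opening with loss of bromide and silicon enlarges the ring to A3, 7-(benzyloxy)-4-[2,5-bis(benzyloxy)-4-methoxy-7-methylnaphthalen-1-yl]-2-bromo-8-methoxy-3-methylnaphthalen-1-ol.
- For: it is classical ionic chemistry needing no electrolysis. The bromine is removed in the final hydrogenolysis, so the end-game is shorter than here.
- Against: the indanone needs the C1'–half A bond made at an sp3 carbon, by adding a hindered naphthyl nucleophile to an indenone or by a cationic cyclisation. The electrophilic carbene can also attack the dialkoxy ring of half A. The enol ether is tetrasubstituted and sits next to the bulky aryl group.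
- Comparison: the chosen route is more convergent. Both partners come from simple benzenoid starting materials in a few steps each, and the only reactive intermediate that meets half A is a carbon radical that adds to the alkyne two atoms away from it.

Key step: step 14

## Route

Step 1
Reactants: 1 2,3-dihydroxybenzoic acid
Product: 2 ethyl 2,3-dihydroxybenzoate
Conditions: EtOH, H2SO4 (cat.), reflux
Reagents that add atoms: ethanol, CCO
Why: Fischer esterification; the ethyl ester is chosen so that the later Claisen step releases only ethoxide.

Step 2
Reactants: 2 ethyl 2,3-dihydroxybenzoate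
Product: 3 ethyl 3-(benzyloxy)-2-hydroxybenzoate
Conditions: BnBr (1.0 equiv), K2CO3, DMF, rt
Reagents that add atoms: benzyl bromide, BrCc1ccccc1
Why: Williamson etherification; the C2 hydroxyl is held in a hydrogen bond to the ester carbonyl and its phenoxide is delocalised into the ester, so one equivalent of benzyl bromide should take the C3 oxygen.

Step 3
Reactants: 3 ethyl 3-(benzyloxy)-2-hydroxybenzoate
Product: 4 ethyl 3-(benzyloxy)-2-methoxybenzoate
Conditions: MeI, K2CO3, DMF, 50 °C
Reagents that add atoms: iodomethane, CI
Why: Williamson methylation of the chelated phenol, which needs a dipolar solvent and gentle heating; the ester and benzyl ether are inert.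

Step 4
Reactants: 4 ethyl 3-(benzyloxy)-2-methoxybenzoate
Product: 5 ethyl 3-[3-(benzyloxy)-2-methoxyphenyl]-3-oxopropanoate
Conditions: EtOAc, LiN(SiMe3)2 (2.5 equiv), THF, −78 °C to 0 °C; aq. NH4Cl
Reagents that add atoms: ethyl acetate, CCOC(C)=O
Why: Crossed Claisen condensation; the lithium enolate of ethyl acetate acylates on the non-enolisable benzoate, and the excess base stores the product as its enolate so that it is not attacked again.

Step 5
Reactants: 6 orcinol (5-methylbenzene-1,3-diol)
Product: 7 2-iodo-5-methylbenzene-1,3-diol
Conditions: I2, NaHCO3, H2O, 0 °C to rt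
Reagents that add atoms: iodine, II
Why: Electrophilic aromatic iodination; resorcinols in aqueous hydrogencarbonate are known to take iodine at the carbon between the two hydroxyls, and the methyl group further shields C4 and C6.

Step 6
Reactants: 7 2-iodo-5-methylbenzene-1,3-diol
Product: 8 3-(benzyloxy)-2-iodo-5-methylphenol
Conditions: BnBr (1.0 equiv), K2CO3, acetone, reflux
Reagents that add atoms: benzyl bromide, BrCc1ccccc1
Why: Williamson etherification of one of two equivalent phenols; with one equivalent of halide the mono-ether should be the main product, and it is separable from diether and diol by its acidity.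

Step 7
Reactants: 8 3-(benzyloxy)-2-iodo-5-methylphenol
Product: 9 3-(benzyloxy)-2-iodo-5-methylphenyl trifluoromethanesulfonate
Conditions: Tf2O, pyridine, CH2Cl2, 0 °C
Reagents that add atoms: trifluoromethanesulfonic anhydride, O=S(=O)(OS(=O)(=O)C(F)(F)F)C(F)(F)F
Why: O-Sulfonylation of the remaining phenol gives the ortho-iodoaryl triflate, a standard precursor for releasing an aryne at low temperature.

Step 8
Reactants: 10 1,1-dimethoxyethene
Product: 11 4,4-dimethoxybut-3-en-2-one
Conditions: AcCl, Et3N, Et2O, 0 °C to rt
Reagents that add atoms: acetyl chloride, CC(Cl)=O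
Why: C-Acylation of the ketene acetal at its nucleophilic CH2 carbon followed by loss of HCl gives the β,β-dimethoxy enone, a stable vinylogous ester.

Step 9
Reactants: 11 4,4-dimethoxybut-3-en-2-one
Product: 12 [(4,4-dimethoxybuta-1,3-dien-2-yl)oxy]trimethylsilane
Conditions: LiN(i-Pr)2, THF, −78 °C; Me3SiCl
Reagents that add atoms: chlorotrimethylsilane, C[Si](C)(C)Cl
Why: Kinetic enolisation of the methyl ketone and O-silylation (silyl enol ether formation); the acetyl methyl group holds the only acidic hydrogens.

Step 10
Reactants: 9 3-(benzyloxy)-2-iodo-5-methylphenyl trifluoromethanesulfonate; 12 [(4,4-dimethoxybuta-1,3-dien-2-yl)oxy]trimethylsilane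
Product: 15 5-(benzyloxy)-4-methoxy-7-methylnaphthalen-2-ol, via 3-(benzyloxy)-5-methylbenzyne 13 (not isolated), via cycloadduct silyl enol ether 14 (not isolated)
Conditions: n-BuLi added to 9 and 12 (3 equiv), THF, −78 °C; then 1 M HCl, rt
Reagents that add atoms: none
Why: Iodine–lithium exchange and loss of triflate release aryne 13, whose benzyloxy group makes the carbon meta to oxygen the electrophilic one; the nucleophilic CH2 end of 12 bonds there and the acetal carbon bonds next to the benzyloxy group (aryne Diels–Alder reaction). Acid work-up hydrolyses the silyl enol ether of 14 and expels one methoxy group, so the ring aromatises with OMe on C4 peri to C5–OBn and a free OH on C2.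

Step 11
Reactants: 15 5-(benzyloxy)-4-methoxy-7-methylnaphthalen-2-ol
Product: 16 5-(benzyloxy)-1-iodo-4-methoxy-7-methylnaphthalen-2-ol
Conditions: N-iodosuccinimide (1.0 equiv), MeCN, 0 °C, dark
Reagents that add atoms: N-iodosuccinimide, O=C1CCC(=O)N1I
Why: Electrophilic iodination of a 2-naphthol goes to C1, which here is also para to the C4 methoxy group; one equivalent at low temperature should prevent a second iodination.

Step 12
Reactants: 16 5-(benzyloxy)-1-iodo-4-methoxy-7-methylnaphthalen-2-ol
Product: 17 5-(benzyloxy)-1-iodo-4-methoxy-7-methylnaphthalen-2-yl 2,2-dimethylpropanoate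
Conditions: t-BuCOCl, Et3N, DMAP (cat.), CH2Cl2, 0 °C to rt
Reagents that add atoms: 2,2-dimethylpropanoyl chloride, CC(C)(C)C(Cl)=O
Why: DMAP-catalysed acylation of the hindered naphthol; the pivalate places no C–H bond 1,5 to the later vinyl radical, lowers the electron density of half A, and is cleaved without an extra step in step 15.

Step 13
Reactants: 17 5-(benzyloxy)-1-iodo-4-methoxy-7-methylnaphthalen-2-yl 2,2-dimethylpropanoate; 18 propyne
Product: 19 5-(benzyloxy)-4-methoxy-7-methyl-1-(prop-1-yn-1-yl)naphthalen-2-yl 2,2-dimethylpropanoate
Conditions: propyne (excess), Pd(PPh3)2Cl2 (5 mol%), CuI (10 mol%), Et3N, THF, 50 °C, sealed vessel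
Reagents that add atoms: none
Why: Sonogashira coupling; the aryl iodide is flanked on both sides, but the partner is a slim copper acetylide, and the tertiary amine does not attack the pivalate.

Step 14
Reactants: 5 ethyl 3-[3-(benzyloxy)-2-methoxyphenyl]-3-oxopropanoate; 19 5-(benzyloxy)-4-methoxy-7-methyl-1-(prop-1-yn-1-yl)naphthalen-2-yl 2,2-dimethylpropanoate
Product: 20 ethyl 7-(benzyloxy)-4-{5-(benzyloxy)-2-[(2,2-dimethylpropanoyl)oxy]-4-methoxy-7-methylnaphthalen-1-yl}-1-hydroxy-8-methoxy-3-methylnaphthalene-2-carboxylate
Conditions: undivided cell, reticulated vitreous carbon anode, Pt cathode, constant current; Fe(C5H5)2 (10 mol%), Na2CO3, n-Bu4NBF4, THF/EtOH (5:1), 65 °C; 5 in excess (2.5 equiv)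
Reagents that add atoms: none
Why: The anode turns Fe(C5H5)2 into [Fe(C5H5)2]+, which should oxidise the enolate of 5 to the radical at C3' at a potential well below that of the naphthalene ethers, while the cathode reduces ethanol to H2 and ethoxide and so keeps the enolate supplied. The electrophilic radical should add to the methyl-bearing alkyne carbon of 19, the less hindered end and the one that leaves a linear vinyl radical conjugated with half A; this forms C2'–C3' and puts methyl on C2' and half A on C1'. The vinyl radical then attacks the one free ortho carbon of the aroyl ring, C8a', in a six-membered closure by homolytic aromatic substitution (6-exo-trig with respect to the C8a'=C8' bond), forming C1'–C8a'. A second one-electron oxidation and loss of a proton restore aromaticity, and the C4' ketone enolises to the hydrogen-bonded naphthol. The closest known reaction type is the Fe(C5H5)2-mediated anodic annulation of 1,3-dicarbonyl compounds with aryl alkynes to 1-naphthols, the electrochemical relative of oxidative radical annulations with Mn(OAc)3; only the bulk of the aryl group on the alkyne goes beyond it. No stereocentre is formed and the biaryl axis arises as the racemate. Three selectivities are needed: the site of oxidation, secured by the low potential of the mediator and by the pivalate on half A; the direction of addition, secured by sterics and by the aryl-stabilised vinyl radical; and ring closure over hydrogen transfer, secured by the C5' methoxy group blocking the second ortho position and by the lack of any C–H bond 1,5 to the radical.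

Step 15
Reactants: 20 ethyl 7-(benzyloxy)-4-{5-(benzyloxy)-2-[(2,2-dimethylpropanoyl)oxy]-4-methoxy-7-methylnaphthalen-1-yl}-1-hydroxy-8-methoxy-3-methylnaphthalene-2-carboxylate
Product: 21 7-(benzyloxy)-4-[5-(benzyloxy)-2-hydroxy-4-methoxy-7-methylnaphthalen-1-yl]-1-hydroxy-8-methoxy-3-methylnaphthalene-2-carboxylic acid
Conditions: KOH (excess), EtOH/H2O (3:1), reflux, Ar; then 1 M HCl
Reagents that add atoms: potassium hydroxide, [K+].[OH-]
Why: Saponification; the ester is hindered and hydrogen-bonded to the naphthol, so excess hydroxide at reflux is used, which also cleaves the aryl pivalate, while benzyl and methyl ethers are inert to base.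

Step 16
Reactants: 21 7-(benzyloxy)-4-[5-(benzyloxy)-2-hydroxy-4-methoxy-7-methylnaphthalen-1-yl]-1-hydroxy-8-methoxy-3-methylnaphthalene-2-carboxylic acid
Product: 22 7-(benzyloxy)-4-[5-(benzyloxy)-2-hydroxy-4-methoxy-7-methylnaphthalen-1-yl]-8-methoxy-3-methylnaphthalen-1-ol
Conditions: Cu2O (10 mol%), 1,10-phenanthroline (20 mol%), NMP/quinoline (3:1), 170 °C, Ar
Reagents that add atoms: none
Why: Copper-catalysed protodecarboxylation of an ortho-substituted aromatic acid, made easier because the acid is a vinylogous β-keto acid in its keto tautomer; benzyl ethers tolerate the temperature under argon.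

Step 17
Reactants: 22 7-(benzyloxy)-4-[5-(benzyloxy)-2-hydroxy-4-methoxy-7-methylnaphthalen-1-yl]-8-methoxy-3-methylnaphthalen-1-ol
Product: 23 4,5'-dimethoxy-2',7-dimethyl-1,1'-binaphthalene-2,4',5,6'-tetrol (the target)
Conditions: H2 (1 atm), Pd/C (10%), EtOAc/MeOH, rt
Reagents that add atoms: none
Why: Hydrogenolysis of the two benzyl ethers over palladium on carbon; the aryl methyl ethers and the naphthalene rings are untouched at 1 atm and room temperature.

## Compound list

1 | 2,3-dihydroxybenzoic acid | O=C(O)c1cccc(O)c1O | starting material
2 | ethyl 2,3-dihydroxybenzoate | CCOC(=O)c1cccc(O)c1O | intermediate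
3 | ethyl 3-(benzyloxy)-2-hydroxybenzoate | CCOC(=O)c1cccc(OCc2ccccc2)c1O | intermediate
4 | ethyl 3-(benzyloxy)-2-methoxybenzoate | CCOC(=O)c1cccc(OCc2ccccc2)c1OC | intermediate
5 | ethyl 3-[3-(benzyloxy)-2-methoxyphenyl]-3-oxopropanoate | CCOC(=O)CC(=O)c1cccc(OCc2ccccc2)c1OC | intermediate
6 | orcinol (5-methylbenzene-1,3-diol) | Cc1cc(O)cc(O)c1 | starting material
7 | 2-iodo-5-methylbenzene-1,3-diol | Cc1cc(O)c(I)c(O)c1 | intermediate
8 | 3-(benzyloxy)-2-iodo-5-methylphenol | Cc1cc(O)c(I)c(OCc2ccccc2)c1 | intermediate
9 | 3-(benzyloxy)-2-iodo-5-methylphenyl trifluoromethanesulfonate | Cc1cc(OCc2ccccc2)c(I)c(OS(=O)(=O)C(F)(F)F)c1 | intermediate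
10 | 1,1-dimethoxyethene | C=C(OC)OC | starting material
11 | 4,4-dimethoxybut-3-en-2-one | CC(=O)C=C(OC)OC | intermediate
12 | [(4,4-dimethoxybuta-1,3-dien-2-yl)oxy]trimethylsilane | C=C(O[Si](C)(C)C)C=C(OC)OC | intermediate
13 | 3-(benzyloxy)-5-methylbenzyne (1-(benzyloxy)-5-methyl-2,3-didehydrobenzene) | C1#CC(OCc2ccccc2)=CC(C)=C1 | intermediate
14 | {[5-(benzyloxy)-4,4-dimethoxy-7-methyl-1,4-dihydronaphthalen-2-yl]oxy}trimethylsilane | COC1(OC)C=C(O[Si](C)(C)C)Cc2cc(C)cc(OCc3ccccc3)c21 | intermediate
15 | 5-(benzyloxy)-4-methoxy-7-methylnaphthalen-2-ol | COc1cc(O)cc2cc(C)cc(OCc3ccccc3)c12 | intermediate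
16 | 5-(benzyloxy)-1-iodo-4-methoxy-7-methylnaphthalen-2-ol | COc1cc(O)c(I)c2cc(C)cc(OCc3ccccc3)c12 | intermediate
17 | 5-(benzyloxy)-1-iodo-4-methoxy-7-methylnaphthalen-2-yl 2,2-dimethylpropanoate | COc1cc(OC(=O)C(C)(C)C)c(I)c2cc(C)cc(OCc3ccccc3)c12 | intermediate
18 | propyne | CC#C | starting material
19 | 5-(benzyloxy)-4-methoxy-7-methyl-1-(prop-1-yn-1-yl)naphthalen-2-yl 2,2-dimethylpropanoate | CC#Cc1c(OC(=O)C(C)(C)C)cc(OC)c2c(OCc3ccccc3)cc(C)cc12 | intermediate
20 | ethyl 7-(benzyloxy)-4-{5-(benzyloxy)-2-[(2,2-dimethylpropanoyl)oxy]-4-methoxy-7-methylnaphthalen-1-yl}-1-hydroxy-8-methoxy-3-methylnaphthalene-2-carboxylate | CCOC(=O)c1c(C)c(-c2c(OC(=O)C(C)(C)C)cc(OC)c3c(OCc4ccccc4)cc(C)cc23)c2ccc(OCc3ccccc3)c(OC)c2c1O | intermediate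
21 | 7-(benzyloxy)-4-[5-(benzyloxy)-2-hydroxy-4-methoxy-7-methylnaphthalen-1-yl]-1-hydroxy-8-methoxy-3-methylnaphthalene-2-carboxylic acid | OC(=O)c1c(C)c(-c2c(O)cc(OC)c3c(OCc4ccccc4)cc(C)cc23)c2ccc(OCc3ccccc3)c(OC)c2c1O | intermediate
22 | 7-(benzyloxy)-4-[5-(benzyloxy)-2-hydroxy-4-methoxy-7-methylnaphthalen-1-yl]-8-methoxy-3-methylnaphthalen-1-ol | Cc1cc(O)c2c(OC)c(OCc3ccccc3)ccc2c1-c1c(O)cc(OC)c2c(OCc3ccccc3)cc(C)cc12 | intermediate
23 | 4,5'-dimethoxy-2',7-dimethyl-1,1'-binaphthalene-2,4',5,6'-tetrol | COc1cc(O)c(-c2c(C)cc(O)c3c(OC)c(O)ccc23)c2cc(C)cc(O)c12 | target

## Step count and least certain steps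

Total: 17 steps. Longest linear sequence: 11 steps (6 to 23 through steps 5, 6, 7, 10, 11, 12, 13, 14, 15, 16 and 17).

**Step 14 (key step).** The bulky aryl group may slow both the radical addition and the closure onto C8a'. The vinyl radical may then be diverted by hydrogen abstraction from the solvent or by closure through a carbonyl oxygen. The electron-rich half A may be oxidised directly at the anode. The basic alcoholic medium may cleave the pivalate, after which the freed naphthol would cyclise onto the alkyne.
Fallback, from 5 and 19 back to 20: the same radical is made reductively from an isolated bromide, without an anode or an alkoxide base. Treating 5 with N-bromosuccinimide and catalytic NH4OAc in Et2O should give ethyl 3-[3-(benzyloxy)-2-methoxyphenyl]-2-bromo-3-oxopropanoate F1. Irradiating F1 and 19 with blue light in DMF in the presence of Ir(ppy)3 (1 mol%) and 2,6-dimethylpyridine is a known photoredox annulation of 2-bromo-1,3-dicarbonyl compounds with alkynes. The excited iridium complex reduces the C–Br bond, the radical adds and cyclises as in step 14, and the oxidised catalyst re-aromatises the ring, giving 20.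

**Step 10.** Aryne additions to polarised dienes are not fully concerted. The intermediate may close to a four-membered ring at the enol ether end, or transfer a proton, instead of forming the six-membered ring. The butyl reagent may add to the aryne, and the diene may hydrolyse before it reacts.
Fallback, from 8 back to 15: the ring is built by ionic steps. O-Silylation of 8 with hexamethyldisilazane, then n-BuLi at −78 °C (iodine–lithium exchange and shift of silicon from oxygen to carbon) and Tf2O should give 3-(benzyloxy)-5-methyl-2-(trimethylsilyl)phenyl trifluoromethanesulfonate F2. CsF in MeCN releases the same aryne 13 from F2 in the presence of methyl acetoacetate; aryne acyl-alkylation (insertion into the C–C bond of the β-keto ester, acyl group next to the benzyloxy group) should give methyl 2-[2-acetyl-3-(benzyloxy)-5-methylphenyl]acetate F3. An intramolecular Claisen condensation (KOC(CH3)3, THF) closes F3 to 8-(benzyloxy)-6-methylnaphthalene-1,3-diol F4. The O-3 hydroxyl, which is not hydrogen-bonded to the peri benzyloxy group, is silylated selectively (i-Pr3SiCl, imidazole) to 8-(benzyloxy)-6-methyl-3-{[tri(propan-2-yl)silyl]oxy}naphthalen-1-ol F5. Methylation of the peri hydroxyl (MeI, K2CO3, DMF) gives {[5-(benzyloxy)-4-methoxy-7-methylnaphthalen-2-yl]oxy}tri(propan-2-yl)silane F6, and Bu4NF returns 15.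

**Step 13.** Oxidative addition into the doubly flanked, electron-rich iodide may be slow. The alkyne may then be lost by evaporation or by copper-mediated homocoupling. Slow aminolysis of the pivalate would be followed by ring closure of the naphthol onto the alkyne.
Fallback, from 17 back to 19: a Stille coupling with preformed tributyl(prop-1-yn-1-yl)stannane and Pd(PPh3)4 in toluene at 100 °C. It needs no gas, no copper acetylide and no amine, and makes no new intermediate.

**Step 16.** Decarboxylation may be incomplete at temperatures that the two free naphthols and the benzyl ethers tolerate, or the material may be lost by oxidation at high temperature.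
Fallback, from 21 to the target 23, bypassing 22: the carboxyl group is replaced by bromine at low temperature. N-Bromosuccinimide in MeCN at −20 °C attacks the carboxyl-bearing carbon ortho to the naphthol with loss of CO2 (halodecarboxylation of an ortho-hydroxy aromatic acid), giving 7-(benzyloxy)-4-[5-(benzyloxy)-2-hydroxy-4-methoxy-7-methylnaphthalen-1-yl]-2-bromo-8-methoxy-3-methylnaphthalen-1-ol F7. Hydrogenation of F7 over Pd/C with Et3N removes the bromine and both benzyl groups in one operation and gives 23. Any extra bromine introduced on half A would be removed in the same operation.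

## Further compounds

F1 | step 14 | ethyl 3-[3-(benzyloxy)-2-methoxyphenyl]-2-bromo-3-oxopropanoate | CCOC(=O)C(Br)C(=O)c1cccc(OCc2ccccc2)c1OC
F2 | step 10 | 3-(benzyloxy)-5-methyl-2-(trimethylsilyl)phenyl trifluoromethanesulfonate | Cc1cc(OCc2ccccc2)c([Si](C)(C)C)c(OS(=O)(=O)C(F)(F)F)c1
F3 | step 10 | methyl 2-[2-acetyl-3-(benzyloxy)-5-methylphenyl]acetate | COC(=O)Cc1cc(C)cc(OCc2ccccc2)c1C(C)=O
F4 | step 10 | 8-(benzyloxy)-6-methylnaphthalene-1,3-diol | Cc1cc(OCc2ccccc2)c2c(O)cc(O)cc2c1
F5 | step 10 | 8-(benzyloxy)-6-methyl-3-{[tri(propan-2-yl)silyl]oxy}naphthalen-1-ol | Cc1cc(OCc2ccccc2)c2c(O)cc(O[Si](C(C)C)(C(C)C)C(C)C)cc2c1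
F6 | step 10 | {[5-(benzyloxy)-4-methoxy-7-methylnaphthalen-2-yl]oxy}tri(propan-2-yl)silane | COc1cc(O[Si](C(C)C)(C(C)C)C(C)C)cc2cc(C)cc(OCc3ccccc3)c12
F0 | step 13 | none | none
F7 | step 16 | 7-(benzyloxy)-4-[5-(benzyloxy)-2-hydroxy-4-methoxy-7-methylnaphthalen-1-yl]-2-bromo-8-methoxy-3-methylnaphthalen-1-ol | Cc1c(Br)c(O)c2c(OC)c(OCc3ccccc3)ccc2c1-c1c(O)cc(OC)c2c(OCc3ccccc3)cc(C)cc12
A1 | alternative 1 | 5-(benzyloxy)-1-[4,6-bis(benzyloxy)-5-methoxy-2-methylnaphthalen-1-yl]-4-methoxy-7-methylnaphthalen-2-ol | COc1cc(O)c(-c2c(C)cc(OCc3ccccc3)c3c(OC)c(OCc4ccccc4)ccc23)c2cc(C)cc(OCc3ccccc3)c12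
A2 | alternative 2 | 6-(benzyloxy)-1-[2,5-bis(benzyloxy)-4-methoxy-7-methylnaphthalen-1-yl]-4-hydroxy-5-methoxynaphthalene-2-carbaldehyde | O=Cc1cc(O)c2c(OC)c(OCc3ccccc3)ccc2c1-c1c(OCc2ccccc2)cc(OC)c2c(OCc3ccccc3)cc(C)cc12
A3 | alternative 3 | 7-(benzyloxy)-4-[2,5-bis(benzyloxy)-4-methoxy-7-methylnaphthalen-1-yl]-2-bromo-8-methoxy-3-methylnaphthalen-1-ol | Cc1c(Br)c(O)c2c(OC)c(OCc3ccccc3)ccc2c1-c1c(OCc2ccccc2)cc(OC)c2c(OCc3ccccc3)cc(C)cc12
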